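**Plan**
- Retrosynthesis: remove Cl from C5, open ring B at O2–C3 to give an alkynol, then cut C3–C9. This leaves a ring A enynone and a ring C vinyl iodide.
- Ring A is cut at C4–C4a (acetylide addition with oxidative transposition), C5=C6 (metathesis) and C8–C8a (aldol). The side chain is cut at C9=C10 (iodo-olefination), O1'–C2' (epoxide opening) and C2'=C11 (Wittig).
- Enabling feature: C2', the ring C carbon bonded to O1', and the tertiary carbinol C11 are neighbouring C–O stereocentres. They correspond to the two carbons of an E-trisubstituted 2,3-epoxy alcohol whose C2'–O bond has been displaced by the C5' hydroxyl.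
- Forward order: ring C closes first (step 6) and ring A by metathesis (step 15). The fragments join at step 21, ring B closes last (step 23), and C5 is then chlorinated.
- Stereochemistry: C3' comes from BINAP–Ru hydrogenation. C11 and C2' come from Sharpless epoxidation with D-(−)-DIPT, followed by inversion at C2'. C7 comes from (R)-2-methylglycidol, and C8 and C8a from an Evans syn-aldol with (R)-4-benzyloxazolidinone.

Key step: step 6

Numbering: ring A = C4a, C5, C6, C7, C8, C8a. Ring B = C1, O2, C3, C4, C4a, C8a. Chain = C9=C10–C11. Ring C = O1', C2'–C5'.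
Assumption: Ru(OAc)2[(R)-BINAP] is taken to give the S lactone from the α-methylene lactone, the sense associated with exocyclic methylene lactones; the sense of induction is a property of the ligand enantiomer only.

**Fragment 1 (ring C vinyl iodide)**

Step 1
Reactants: 1 3-methylideneoxolan-2-one (α-methylene-γ-butyrolactone)
Product: 2 (3S)-3-methyloxolan-2-one
Conditions: H2 (100 atm), Ru(OAc)2[(R)-BINAP] (0.5 mol %), CH2Cl2, 50 °C
Reagents that add atoms: none
Why: BINAP–ruthenium asymmetric hydrogenation of an exocyclic α-methylene lactone, in which the lactone carbonyl anchors the alkene on divalent ruthenium and the R ligand should direct both hydrogens to the face that makes C3' S.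

Step 2
Reactants: 2 (3S)-3-methyloxolan-2-one
Product: 3 (3S)-3-methyloxolan-2-ol (lactol, both anomers)
Conditions: i-Bu2AlH (1.1 equiv), CH2Cl2, −78 °C
Reagents that add atoms: none
Why: Partial lactone reduction with i-Bu2AlH stops at the aluminium hemiacetal at low temperature, so the aldehyde oxidation level is reached without touching C3'.

Step 3
Reactants: 3 (3S)-3-methyloxolan-2-ol; 4 ethyl 2-(triphenylphosphoranylidene)propanoate
Product: 5 ethyl (2E,4S)-6-hydroxy-2,4-dimethylhex-2-enoate
Conditions: PhMe, 80 °C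
Reagents that add atoms: none
Why: Wittig olefination of the hydroxy-aldehyde tautomer of the lactol with a stabilised α-methyl ylide is reliably E-selective and mild enough to leave the α-stereocentre C3' intact.

Step 4
Reactants: 5 ethyl (2E,4S)-6-hydroxy-2,4-dimethylhex-2-enoate
Product: 6 (2E,4S)-2,4-dimethylhex-2-ene-1,6-diol
Conditions: i-Bu2AlH (3.3 equiv), CH2Cl2, −78 → 0 °C
Reagents that add atoms: none
Why: 1,2-Reduction of the enoate with i-Bu2AlH gives the E-allylic alcohol needed for directed epoxidation and leaves the alkene geometry and C3' unchanged.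

Step 5
Reactants: 6 (2E,4S)-2,4-dimethylhex-2-ene-1,6-diol
Product: 7 (3S)-3-[(2R,3R)-3-(hydroxymethyl)-3-methyloxiran-2-yl]butan-1-ol (epoxy diol; C3' S, C2' R, C11 R)
Conditions: Ti(OiPr)4 (20 mol %), D-(−)-DIPT (24 mol %), t-BuOOH (2 equiv, decane), 4 Å MS, CH2Cl2, −25 °C
Reagents that add atoms: tert-butyl hydroperoxide, CC(C)(C)OO
Why: Sharpless asymmetric epoxidation, in which the D-(−)-tartrate–titanium complex delivers oxygen syn to the face of the E-2-methyl allylic alcohol that gives the 2R,3R epoxide (C11 R, C2' R), reagent control overriding the remote C3' centre, and any oxolane formed prematurely is already 8 and is carried along.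

Step 6
Reactants: 7 (3S)-3-[(2R,3R)-3-(hydroxymethyl)-3-methyloxiran-2-yl]butan-1-ol
Product: 8 (2R)-2-[(2S,3S)-3-methyloxolan-2-yl]propane-1,2-diol
Conditions: Ti(OiPr)4 (1.2 equiv), CH2Cl2, 0 °C → rt; aq. tartaric acid
Reagents that add atoms: none
Why: Ti(OiPr)4 exchanges isopropoxide for the C10 alkoxide and binds the epoxide oxygen in a five-membered chelate, which polarises the C2'–O bond remote from the carbinol, and the tethered C5' oxygen displaces it from the rear in an SN2 process. The closest known reaction type is the titanium-assisted C3-selective opening of 2,3-epoxy alcohols, used here in its intramolecular hydroxy-epoxide form. Ring C closes in the 5-exo-tet mode by forming O1'–C2'. C2' is the one stereocentre that is rewritten: inversion of the R epoxide carbon gives 2'S, trans to the C3' methyl group, whereas C11 keeps its C–O bond and its R configuration and C3' is a spectator. The step needs attack at C2' and not 6-endo attack at the tertiary C11, and the chelate, the electron-withdrawing C10 oxygen that disfavours cationic character at C11, the steric shielding of the fully substituted C11 and the shorter 5-exo trajectory all point the same way. The mild aprotic medium should suppress SN1 leakage and Payne migration, so no erosion at C2' is expected.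

Step 7
Reactants: 8 (2R)-2-[(2S,3S)-3-methyloxolan-2-yl]propane-1,2-diol
Product: 9 (2S,3S)-2-[(2R)-1,2-bis(triethylsilyloxy)propan-2-yl]-3-methyloxolane
Conditions: Et3SiOTf (2.4 equiv), 2,6-lutidine, CH2Cl2, −78 → 0 °C
Reagents that add atoms: triethylsilyl triflate, CC[Si](CC)(CC)OS(=O)(=O)C(F)(F)F
Why: A silyl triflate with a hindered pyridine base silylates the primary and the congested tertiary hydroxyl in one operation.

Step 8
Reactants: 9 (2S,3S)-2-[(2R)-1,2-bis(triethylsilyloxy)propan-2-yl]-3-methyloxolane
Product: 10 (2S)-2-[(2S,3S)-3-methyloxolan-2-yl]-2-(triethylsilyloxy)propanal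
Conditions: (COCl)2, DMSO, CH2Cl2, −78 → −40 °C; Et3N, → 0 °C
Reagents that add atoms: none
Why: Swern oxidation applied to a bis(triethylsilyl) ether, where only the unhindered primary silyl ether oxygen attacks the chlorosulfonium ion and is oxidised to the aldehyde, while the tertiary ether survives and the fully substituted C11 cannot epimerise.

Step 9
Reactants: 10 (2S)-2-[(2S,3S)-3-methyloxolan-2-yl]-2-(triethylsilyloxy)propanal
Product: 11 (2S,3S)-2-[(2R,3E)-4-iodo-2-(triethylsilyloxy)but-3-en-2-yl]-3-methyloxolane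
Conditions: CrCl2 (6 equiv), CHI3 (2 equiv), THF, 0 °C → rt
Reagents that add atoms: iodoform, IC(I)I
Why: Takai olefination, whose gem-dichromium reagent adds to the aldehyde and eliminates anti to give the E-vinyl iodide, a preference reinforced by the quaternary neighbour C11.

**Fragment 2 (ring A enynone)**

Step 10
Reactants: 12 [(2R)-2-methyloxiran-2-yl]methanol ((R)-2-methylglycidol)
Product: 13 (2S)-2-methylbut-3-ene-1,2-diol
Conditions: Me3S+ I− (4 equiv), n-BuLi (3.9 equiv), THF, −10 °C → rt
Reagents that add atoms: trimethylsulfonium iodide, C[S+](C)C.[I-]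
Why: One-carbon homologation of a terminal epoxide to an allylic alcohol with dimethylsulfonium methylide (attack at the CH2 terminus, then loss of Me2S), in which no bond to the stereocentre breaks, so the configuration of 12 becomes C7 and the descriptor changes from R to S only through the priority rules.

Step 11
Reactants: 13 (2S)-2-methylbut-3-ene-1,2-diol
Product: 14 (2S)-2-methyl-1,2-bis(triethylsilyloxy)but-3-ene
Conditions: Et3SiOTf (2.4 equiv), 2,6-lutidine, CH2Cl2, 0 °C
Reagents that add atoms: triethylsilyl triflate, CC[Si](CC)(CC)OS(=O)(=O)C(F)(F)F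
Why: Exhaustive silylation with the triflate covers the tertiary allylic hydroxyl and makes the small polar diol easy to handle.

Step 12
Reactants: 14 (2S)-2-methyl-1,2-bis(triethylsilyloxy)but-3-ene
Product: 15 (2S)-2-methyl-2-(triethylsilyloxy)but-3-enal
Conditions: (COCl)2, DMSO, CH2Cl2, −78 → −40 °C; Et3N, → 0 °C
Reagents that add atoms: none
Why: The same selective Swern oxidation of a primary triethylsilyl ether as in step 8 gives a non-enolisable aldehyde whose quaternary C7 cannot racemise.

Step 13
Reactants: 16 (4R)-4-benzyl-1,3-oxazolidin-2-one; 17 pent-4-enoyl chloride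
Product: 18 (4R)-4-benzyl-3-(pent-4-enoyl)-1,3-oxazolidin-2-one
Conditions: n-BuLi, THF, −78 °C; then 17, → 0 °C
Reagents that add atoms: none
Why: N-Acylation of the lithiated oxazolidinone with an acid chloride is the standard entry to Evans imides.

Step 14
Reactants: 18 (4R)-4-benzyl-3-(pent-4-enoyl)-1,3-oxazolidin-2-one; 15 (2S)-2-methyl-2-(triethylsilyloxy)but-3-enal
Product: 20 (4R)-4-benzyl-3-[(2R,3R,4S)-3-hydroxy-4-methyl-2-(prop-2-enyl)-4-(triethylsilyloxy)hex-5-enoyl]-1,3-oxazolidin-2-one, via Z-boron enolate 19 (not isolated)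
Conditions: n-Bu2BOTf, Et3N, CH2Cl2, −78 → 0 °C; 15, −78 → 0 °C; H2O2, MeOH, pH 7 buffer
Reagents that add atoms: dibutylboron triflate, CCCCB(CCCC)OS(=O)(=O)C(F)(F)F (its boron is carried by 19 only and leaves in the oxidative work-up)
Why: Evans syn-aldol reaction via the Z-boron enolate and a chair Zimmerman–Traxler transition state, the benzyl group of the R auxiliary shielding one enolate face so that C8a and C8 are set as 2R,3R (8aS,8R in the target), while C7, whose methyl and vinyl groups are of similar size, exerts little bias of its own.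

Step 15
Reactants: 20 aldol adduct
Product: 21 (4R)-4-benzyl-3-{[(1R,5S,6R)-6-hydroxy-5-methyl-5-(triethylsilyloxy)cyclohex-3-en-1-yl]carbonyl}-1,3-oxazolidin-2-one
Conditions: second-generation Grubbs catalyst RuCl2(=CHPh)(PCy3)(SIMes) (5 mol %), CH2Cl2, 40 °C
Reagents that add atoms: none
Why: Ring-closing metathesis of two monosubstituted alkenes closes the six-membered ring A at C5=C6 with loss of ethene and tolerates the free hydroxyl and the imide.

Step 16
Reactants: 21 cyclohexene imide
Product: 22 (1R,2S,6S)-6-(hydroxymethyl)-2-methyl-2-(triethylsilyloxy)cyclohex-3-en-1-ol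
Conditions: LiBH4 (2 equiv), THF, 0 °C → rt
Reagents that add atoms: none
Why: Reductive cleavage of the imide with LiBH4 gives the C1 primary alcohol without epimerising C8a and returns the auxiliary.

Step 17
Reactants: 22 (1R,2S,6S)-6-(hydroxymethyl)-2-methyl-2-(triethylsilyloxy)cyclohex-3-en-1-ol
Product: 23 cyclic di-tert-butylsilylene of 22 (O on C1 and O on C8 bridged by Si(t-Bu)2, cis-fused six-membered ring; C7 S, C8 R, C8a S)
Conditions: t-Bu2Si(OTf)2 (1.1 equiv), 2,6-lutidine, CH2Cl2, 0 °C
Reagents that add atoms: di-tert-butylsilyl bis(triflate), CC(C)(C)[Si](OS(=O)(=O)C(F)(F)F)(OS(=O)(=O)C(F)(F)F)C(C)(C)C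
Why: The cis-disposed C1 and C8 hydroxyls form a six-membered cyclic silylene with the bis(triflate), one fluoride-labile group that masks both and withstands oxidants and Grignard reagents.

Step 18
Reactants: 23 silylene-protected cyclohexene
Product: 24 (4S,5R,6S)-5-hydroxy-6-(hydroxymethyl)-4-methyl-4-(triethylsilyloxy)cyclohex-2-en-1-one as its di-tert-butylsilylene (ketone at C4a, alkene C5=C6)
Conditions: Rh2(cap)4 (1 mol %, cap = caprolactamate), t-BuOOH (5 equiv), K2CO3, CH2Cl2, rt
Reagents that add atoms: tert-butyl hydroperoxide, CC(C)(C)OO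
Why: Allylic C–H oxidation with Rh2(cap)4 and t-BuOOH, for which C4a carries the only allylic hydrogens because C7 is quaternary, and the peroxy radical should couple at C4a, the allyl terminus remote from the crowded C7.

Step 19
Reactants: 24 ring A enone
Product: 25 (4S,5R,6S)-1-ethynyl-6-(hydroxymethyl)-4-methyl-4-(triethylsilyloxy)cyclohex-2-ene-1,5-diol as its O5,O6'-di-tert-butylsilylene (tertiary carbinol at C4a, either epimer)
Conditions: HC≡CMgBr (3 equiv), THF, −78 → −20 °C
Reagents that add atoms: ethynylmagnesium bromide, C#C[Mg]Br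
Why: Alkynyl Grignard reagents add 1,2 to cyclohexenones faster than they enolise them at low temperature, and the new C4a carbinol centre is erased in the next step so that its configuration is immaterial.

Step 20
Reactants: 25 tertiary allylic-propargylic alcohol
Product: 26 (4S,5R,6R)-3-ethynyl-5-hydroxy-4-(hydroxymethyl)-6-methyl-6-(triethylsilyloxy)cyclohex-2-en-1-one as its di-tert-butylsilylene (ketone at C6, C4a=C5, alkyne C4≡C3)
Conditions: pyridinium chlorochromate C5H5NH[CrO3Cl] (3 equiv), 4 Å MS, CH2Cl2, rt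
Reagents that add atoms: pyridinium chlorochromate, [O-][Cr](=O)(=O)Cl.c1cc[nH+]cc1
Why: Babler–Dauben oxidative transposition, in which the tertiary chromate ester undergoes a [3,3] shift to C6 and is oxidised there, giving the C6 ketone conjugated with C4a=C5 and the alkyne.

**Union and endgame**

Step 21
Reactants: 26 ring A enynone; 11 ring C vinyl iodide
Product: 27 (4S,5R,6R)-3-[(3E,5R)-5-[(2S,3S)-3-methyloxolan-2-yl]-5-(triethylsilyloxy)hex-3-en-1-ynyl]-5-hydroxy-4-(hydroxymethyl)-6-methyl-6-(triethylsilyloxy)cyclohex-2-en-1-one as its di-tert-butylsilylene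
Conditions: Pd(PPh3)4 (5 mol %), CuI (10 mol %), Et3N, THF, rt, degassed
Reagents that add atoms: none
Why: Sonogashira coupling of a terminal alkyne with an E-vinyl iodide forms C3–C9 with retention of alkene geometry, a tertiary amine being used so that no amine adds to the enynone.

Step 22
Reactants: 27 silylated dienynone
Product: 28 (4S,5R,6R)-5,6-dihydroxy-4-(hydroxymethyl)-3-[(3E,5R)-5-hydroxy-5-[(2S,3S)-3-methyloxolan-2-yl]hex-3-en-1-ynyl]-6-methylcyclohex-2-en-1-one
Conditions: HF·pyridine, pyridine, THF, 0 °C → rt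
Reagents that add atoms: none
Why: Buffered HF·pyridine cleaves the silylene and both triethylsilyl ethers without acid strong enough to ionise the C11 tertiary allylic alcohol.

Step 23
Reactants: 28 tetraol dienynone
Product: 29 (7R,8R,8aS)-7,8-dihydroxy-3-[(1E,3R)-3-hydroxy-3-[(2S,3S)-3-methyloxolan-2-yl]but-1-enyl]-7-methyl-1,7,8,8a-tetrahydro-6H-isochromen-6-one
Conditions: (Ph3P)AuNTf2 (5 mol %), THF–CH2Cl2, 0 °C → rt
Reagents that add atoms: none
Why: Gold-catalysed cycloisomerisation of an alkynol (6-endo-dig hydroalkoxylation), in which the enone at C4a and the vinyl group at C3 polarise the activated alkyne so that the C1 hydroxyl attacks C3 and closes ring B to the fully conjugated dienone, while the C8 hydroxyl could only give a bridgehead alkene and the E-alkene keeps the C11 hydroxyl out of reach.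

Step 24
Reactants: 29 deschloro compound
Product: 30 (7R,8R,8aS)-5-chloro-7,8-dihydroxy-3-[(1E,3R)-3-hydroxy-3-[(2S,3S)-3-methyloxolan-2-yl]but-1-enyl]-7-methyl-1,7,8,8a-tetrahydro-6H-isochromen-6-one (target)
Conditions: NCS (1.05 equiv), MeCN, 0 °C
Reagents that add atoms: N-chlorosuccinimide, O=C1CCC(=O)N1Cl
Why: Electrophilic chlorination of a vinylogous ester with NCS, known to occur at C5 of isochromen-6-ones, where the O2 lone pair relayed through C3=C4–C4a=C5 makes the carbon α to the ketone the most nucleophilic site.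

**Compound list**
1 | 3-methylideneoxolan-2-one | C=C1CCOC1=O | starting material
2 | (3S)-3-methyloxolan-2-one | C[C@H]1CCOC1=O | intermediate
3 | (3S)-3-methyloxolan-2-ol (anomers) | C[C@H]1CCOC1O | intermediate
4 | ethyl 2-(triphenylphosphoranylidene)propanoate | CCOC(=O)C(C)=P(c1ccccc1)(c1ccccc1)c1ccccc1 | starting material
5 | ethyl (2E,4S)-6-hydroxy-2,4-dimethylhex-2-enoate | CCOC(=O)/C(C)=C/[C@@H](C)CCO | intermediate
6 | (2E,4S)-2,4-dimethylhex-2-ene-1,6-diol | OC/C(C)=C/[C@@H](C)CCO | intermediate
7 | (3S)-3-[(2R,3R)-3-(hydroxymethyl)-3-methyloxiran-2-yl]butan-1-ol | C[C@@H](CCO)[C@H]1O[C@]1(C)CO | intermediate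
8 | (2R)-2-[(2S,3S)-3-methyloxolan-2-yl]propane-1,2-diol | C[C@H]1CCO[C@@H]1[C@](C)(O)CO | intermediate
9 | (2S,3S)-2-[(2R)-1,2-bis(triethylsilyloxy)propan-2-yl]-3-methyloxolane | C[C@H]1CCO[C@@H]1[C@](C)(O[Si](CC)(CC)CC)CO[Si](CC)(CC)CC | intermediate
10 | (2S)-2-[(2S,3S)-3-methyloxolan-2-yl]-2-(triethylsilyloxy)propanal | C[C@H]1CCO[C@@H]1[C@](C)(O[Si](CC)(CC)CC)C=O | intermediate
11 | (2S,3S)-2-[(2R,3E)-4-iodo-2-(triethylsilyloxy)but-3-en-2-yl]-3-methyloxolane | C[C@H]1CCO[C@@H]1[C@](C)(O[Si](CC)(CC)CC)/C=C/I | intermediate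
12 | [(2R)-2-methyloxiran-2-yl]methanol | C[C@@]1(CO)CO1 | starting material
13 | (2S)-2-methylbut-3-ene-1,2-diol | C[C@@](O)(CO)C=C | intermediate
14 | (2S)-2-methyl-1,2-bis(triethylsilyloxy)but-3-ene | C[C@@](O[Si](CC)(CC)CC)(CO[Si](CC)(CC)CC)C=C | intermediate
15 | (2S)-2-methyl-2-(triethylsilyloxy)but-3-enal | C[C@@](O[Si](CC)(CC)CC)(C=O)C=C | intermediate
16 | (4R)-4-benzyl-1,3-oxazolidin-2-one | O=C1N[C@H](Cc2ccccc2)CO1 | starting material
17 | pent-4-enoyl chloride | C=CCCC(=O)Cl | starting material
18 | (4R)-4-benzyl-3-(pent-4-enoyl)-1,3-oxazolidin-2-one | C=CCCC(=O)N1C(=O)OC[C@H]1Cc1ccccc1 | intermediate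
19 | Z-dibutylboron enolate of 18 | C=CC/C=C(\OB(CCCC)CCCC)N1C(=O)OC[C@H]1Cc1ccccc1 | intermediate
20 | (4R)-4-benzyl-3-[(2R,3R,4S)-3-hydroxy-4-methyl-2-(prop-2-enyl)-4-(triethylsilyloxy)hex-5-enoyl]-1,3-oxazolidin-2-one | C=C[C@](C)(O[Si](CC)(CC)CC)[C@H](O)[C@@H](CC=C)C(=O)N1C(=O)OC[C@H]1Cc1ccccc1 | intermediate
21 | (4R)-4-benzyl-3-{[(1R,5S,6R)-6-hydroxy-5-methyl-5-(triethylsilyloxy)cyclohex-3-en-1-yl]carbonyl}-1,3-oxazolidin-2-one | C1=C[C@](C)(O[Si](CC)(CC)CC)[C@H](O)[C@@H](C1)C(=O)N1C(=O)OC[C@H]1Cc1ccccc1 | intermediate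
22 | (1R,2S,6S)-6-(hydroxymethyl)-2-methyl-2-(triethylsilyloxy)cyclohex-3-en-1-ol | C1=C[C@](C)(O[Si](CC)(CC)CC)[C@H](O)[C@@H](C1)CO | intermediate
23 | di-tert-butylsilylene of 22 | C1=C[C@](C)(O[Si](CC)(CC)CC)[C@@H]2O[Si](C(C)(C)C)(C(C)(C)C)OC[C@@H]2C1 | intermediate
24 | ring A enone (C4a ketone), silylene-protected | O=C1C=C[C@](C)(O[Si](CC)(CC)CC)[C@@H]2O[Si](C(C)(C)C)(C(C)(C)C)OC[C@@H]21 | intermediate
25 | C4a ethynyl carbinol (C4a epimers), silylene-protected | C#CC1(O)C=C[C@](C)(O[Si](CC)(CC)CC)[C@@H]2O[Si](C(C)(C)C)(C(C)(C)C)OC[C@@H]21 | intermediate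
26 | ring A enynone (C6 ketone), silylene-protected | C#CC1=CC(=O)[C@](C)(O[Si](CC)(CC)CC)[C@@H]2O[Si](C(C)(C)C)(C(C)(C)C)OC[C@@H]21 | intermediate
27 | silylated (9E)-dienynone | C[C@H]1CCO[C@@H]1[C@](C)(O[Si](CC)(CC)CC)/C=C/C#CC1=CC(=O)[C@](C)(O[Si](CC)(CC)CC)[C@@H]2O[Si](C(C)(C)C)(C(C)(C)C)OC[C@@H]21 | intermediate
28 | tetraol (9E)-dienynone | C[C@H]1CCO[C@@H]1[C@](C)(O)/C=C/C#CC1=CC(=O)[C@](C)(O)[C@H](O)[C@@H]1CO | intermediate
29 | deschloro isochromenone | C[C@H]1CCO[C@@H]1[C@](C)(O)/C=C/C1=CC2=CC(=O)[C@](C)(O)[C@H](O)[C@@H]2CO1 | intermediate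
30 | CNP0432723.2 | C[C@H]1CCO[C@@H]1[C@](C)(O)/C=C/C1=CC2=C(Cl)C(=O)[C@](C)(O)[C@H](O)[C@@H]2CO1 | target

**Step count**
Total steps: 24.
Longest linear sequence: 14 steps from 12 (steps 10–12 and 14–24). The side-chain branch from 1 takes 13 steps (steps 1–9 and 21–24).

**Steps most likely to fail**

Step 24. The chlorination may lack site selectivity. Attack could occur at C4 or on the side-chain diene instead of C5, or the unprotected polyol could be oxidised. The fallback installs chlorine on ring A before the alkyne is introduced.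
- It sets out from enone 24, which is treated with PhICl2 and pyridine (addition of chlorine, then dehydrochlorination) to give the 2-chloroenone F1.
- HC≡CMgBr adds 1,2 to give the chloro carbinol F2.
- Pyridinium chlorochromate C5H5NH[CrO3Cl] transposes it to the chloro enynone F3.
- Sonogashira coupling with 11 under Pd(PPh3)4/CuI gives the silylated chloro dienynone F4.
- HF·pyridine frees the chloro tetraol F5.
- (Ph3P)AuNTf2 then closes ring B, so the sequence rejoins the route at the target 30.

Step 23. Ring closure may go astray in two ways: 5-exo-dig attack at C4 may compete, or the Lewis acidic metal may ionise the C11 tertiary allylic alcohol. The fallback is a metal-free amine relay that sets out from 28.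
- Diethylamine adds in a 1,6 sense to the enynone at C3 to give the dienaminone F6.
- On exposure to pyridinium p-toluenesulfonate in CH2Cl2, the C1 hydroxyl replaces the amine by addition–elimination. This can only form the six-membered ring, and it rejoins the route at 29.

Step 18. The peroxy radical may couple at the wrong allyl terminus (C6), hydrogen abstraction beside the bicyclic silylene may be slow, or C8a may epimerise once the ketone is exposed to base for long. The fallback replaces radical C–H peroxidation with a pericyclic hydroxylation that cannot transpose.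
- It sets out from 23. SeO2 (catalytic) with t-BuOOH effects an ene reaction and [2,3] shift that return oxygen to the carbon that lost hydrogen, giving the C4a allylic alcohol F7.
- Dess–Martin periodinane under neutral conditions then oxidises it, rejoining the route at 24.

**Further compounds**
F1 | step 24 | 2-chloro analogue of enone 24 (Cl on C5) | O=C1C(Cl)=C[C@](C)(O[Si](CC)(CC)CC)[C@@H]2O[Si](C(C)(C)C)(C(C)(C)C)OC[C@@H]21
F2 | step 24 | C4a ethynyl carbinol bearing Cl on C5 (C4a epimers) | C#CC1(O)C(Cl)=C[C@](C)(O[Si](CC)(CC)CC)[C@@H]2O[Si](C(C)(C)C)(C(C)(C)C)OC[C@@H]21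
F3 | step 24 | 5-chloro analogue of enynone 26 | C#CC1=C(Cl)C(=O)[C@](C)(O[Si](CC)(CC)CC)[C@@H]2O[Si](C(C)(C)C)(C(C)(C)C)OC[C@@H]21
F4 | step 24 | 5-chloro analogue of dienynone 27 | C[C@H]1CCO[C@@H]1[C@](C)(O[Si](CC)(CC)CC)/C=C/C#CC1=C(Cl)C(=O)[C@](C)(O[Si](CC)(CC)CC)[C@@H]2O[Si](C(C)(C)C)(C(C)(C)C)OC[C@@H]21
F5 | step 24 | 5-chloro analogue of tetraol 28 | C[C@H]1CCO[C@@H]1[C@](C)(O)/C=C/C#CC1=C(Cl)C(=O)[C@](C)(O)[C@H](O)[C@@H]1CO
F6 | step 23 | C3 diethylamino dienaminone from 28 (C3=C4 geometry not controlled) | C[C@H]1CCO[C@@H]1[C@](C)(O)/C=C/C(N(CC)CC)=CC1=CC(=O)[C@](C)(O)[C@H](O)[C@@H]1CO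
F7 | step 18 | C4a allylic alcohol of 23 (carbinol epimers) | OC1C=C[C@](C)(O[Si](CC)(CC)CC)[C@@H]2O[Si](C(C)(C)C)(C(C)(C)C)OC[C@@H]21
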